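## Retrosynthetic overview

1. Target (ring numbering: C1 ring ketone, C2 acyl-bearing carbon, C3 enol carbon, C4 and C5 CH2, C6 carbinol, R) ⇒ C2-acylation (DCC/DMAP, O→C acyl shift) of (4R)-4-silyloxycyclohexane-1,3-dione 10 with (7E,9E)-octadeca-7,9-dienoic acid 18, itself from a Suzuki coupling of two E-alkenyl halves.
2. 10 ⇒ Dieckmann closure (C2–C3) of methyl (R)-4-silyloxy-5-oxohexanoate 9; 9 ⇒ retro-aldol opening of the cyclobutane-fused dioxanones 7 and 8 (second half of a de Mayo sequence).
3. 7 and 8 ⇒ [2+2] photoadduct 3 of commercial dioxinone 1 and ketene diethyl acetal 2. This step makes the C4–C5 and C1–C6 bonds. Its masked cyclobutanone is then reduced under CBS control so that both enantiomers of the racemate receive the same 8R carbinol and converge after the fragmentation.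
4. Enabling feature: in the cyclohexane ring the carbonyl carbons C1 and C3 are joined the long way round by C6–C5–C4, a 1,5-dicarbonyl array with the hydroxyl on C6 directly beside C1. This is a de Mayo retron: C1 and C4 are the two enol carbons of an acetoacetate, C5–C6 is an alkene inserted between them, and the photochemical head-to-tail orientation supplies the α-oxygenation.
5. Ring order: dioxinone ring (purchased) → cyclobutane (step 1, temporary) → both temporary rings opened (step 5) → cyclohexane-1,3-dione ring, the only ring of the target (step 6).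

Key step: step 1

Remark: the target is an enolised 2-acylcyclohexane-1,3-dione; its tautomers are treated as one compound, and the single stereocentre (C6) is R.
Remark: 3 and 4 are racemates whose SMILES show the (1S,6S) enantiomer; 5 and 7 derive from that enantiomer, 6 and 8 from its mirror image.

## Route

Step 1
Reactants: 1 2,2,6-trimethyl-4H-1,3-dioxin-4-one; 2 1,1-diethoxyethene (ketene diethyl acetal)
Product: 3 rac-(1S,6S)-8,8-diethoxy-1,3,3-trimethyl-2,4-dioxabicyclo[4.2.0]octan-5-one
Conditions: hν (450 W medium-pressure Hg lamp, Pyrex filter), 2 (6 equiv), MeCN/acetone 9:1, degassed, 0 °C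
Reagents that add atoms: none
Why: This is the enone–alkene [2+2] photocycloaddition of a 1,3-dioxin-4-one, the first half of a de Mayo sequence: the triplet of 1 adds 2 stepwise through a 1,4-biradical and the cyclobutane closes by radical recombination (four-membered ring, formal [2π+2π], cis ring fusion forced by the six-membered ring). The closest known reaction type is the photocycloaddition of this dioxinone and of cyclohexenones to 1,1-dialkoxyethenes. The bond from C5 of 1 to the CH2 of 2 is the C4–C5 bond of the target, and the bond from C6 of 1 to the acetal carbon of 2 is the C1–C6 bond of the target. The step needs head-to-tail regioselectivity (acetal carbon on the oxygen-bearing β-carbon C6); this follows the usual orientation of electron-rich 1,1-dialkoxyalkenes with triplet enones, where the unsubstituted CH2 bonds to the α-carbon and both radical centres of the biradical are oxygen-stabilised, and it places the future hydroxyl carbon directly beside the future C1 ketone, which ground-state enolate chemistry with a vinyl ether cannot do. The two new stereocentres (C1 and C6 of the bicycle) form as a racemic cis pair and need no control because the retro-aldol of step 5 erases both; the carbinol centre is set in step 3 at the ketone that this step installs in masked form.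

Step 2
Reactants: 3 rac-(1S,6S)-8,8-diethoxy-1,3,3-trimethyl-2,4-dioxabicyclo[4.2.0]octan-5-one
Product: 4 rac-(1S,6S)-1,3,3-trimethyl-2,4-dioxabicyclo[4.2.0]octane-5,8-dione
Conditions: TsOH·H2O (5 mol%), acetone/H2O 20:1, rt
Reagents that add atoms: water, O
Why: Acid-catalysed hydrolysis removes the acyclic diethyl ketal, while the dioxanone acetonide, an acylal-type acetal that opens far more slowly and is buffered by the acetone solvent, should survive, so only C8 is unmasked.

Step 3
Reactants: 4 rac-(1S,6S)-1,3,3-trimethyl-2,4-dioxabicyclo[4.2.0]octane-5,8-dione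
Product: 5 (1S,6S,8R)-8-hydroxy-1,3,3-trimethyl-2,4-dioxabicyclo[4.2.0]octan-5-one and 6 (1R,6R,8R)-8-hydroxy-1,3,3-trimethyl-2,4-dioxabicyclo[4.2.0]octan-5-one (two diastereomers, carried on together)
Conditions: (S)-2-methyl-CBS-oxazaborolidine (20 mol%), BH3·SMe2 (1.0 equiv), THF, −30 °C; MeOH quench
Reagents that add atoms: none
Why: In this Corey–Bakshi–Shibata reduction the ketone binds the catalyst boron anti to the fully substituted ring-fusion carbon C1 (large group) and syn to C7H2 (small group), so hydride should reach the same prochiral carbonyl face in both enantiomers of 4 and give 8R in each, which is the future C6 (R) centre of the target; the two alcohols differ only at C1/C6, which step 5 erases.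

Step 4
Reactants: 5 (1S,6S,8R)-8-hydroxy-1,3,3-trimethyl-2,4-dioxabicyclo[4.2.0]octan-5-one; 6 (1R,6R,8R)-8-hydroxy-1,3,3-trimethyl-2,4-dioxabicyclo[4.2.0]octan-5-one
Product: 7 (1S,6S,8R)-8-[(tert-butyldimethylsilyl)oxy]-1,3,3-trimethyl-2,4-dioxabicyclo[4.2.0]octan-5-one and 8 (1R,6R,8R)-8-[(tert-butyldimethylsilyl)oxy]-1,3,3-trimethyl-2,4-dioxabicyclo[4.2.0]octan-5-one
Conditions: TBSOTf (1.5 equiv), 2,6-lutidine (2.5 equiv), CH2Cl2, 0 °C
Reagents that add atoms: tert-butyldimethylsilyl trifluoromethanesulfonate, CC(C)(C)[Si](C)(C)OS(=O)(=O)C(F)(F)F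
Why: The silyl triflate silylates the hindered secondary cyclobutanol under non-nucleophilic base without touching any stereocentre.

Step 5
Reactants: 7 (1S,6S,8R)-8-[(tert-butyldimethylsilyl)oxy]-1,3,3-trimethyl-2,4-dioxabicyclo[4.2.0]octan-5-one; 8 (1R,6R,8R)-8-[(tert-butyldimethylsilyl)oxy]-1,3,3-trimethyl-2,4-dioxabicyclo[4.2.0]octan-5-one
Product: 9 methyl (4R)-4-[(tert-butyldimethylsilyl)oxy]-5-oxohexanoate
Conditions: K2CO3 (0.2 equiv), MeOH, 0 °C, 1 h; pH 7 buffer
Reagents that add atoms: methanol, CO
Why: Base-catalysed methanolysis of the acylal releases acetone and a cyclobutanolate β to the new ester, which undergoes strain-driven retro-aldol cleavage of the C1–C6 bond (second half of the de Mayo sequence); this erases both ring-fusion stereocentres, so 7 and 8 should converge on one enantiomer, and the silyloxy stereocentre is not involved.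

Step 6
Reactants: 9 methyl (4R)-4-[(tert-butyldimethylsilyl)oxy]-5-oxohexanoate
Product: 10 (4R)-4-[(tert-butyldimethylsilyl)oxy]cyclohexane-1,3-dione
Conditions: LiN(SiMe3)2 (2.3 equiv), THF, −78 °C (9 added to the base), then 0 °C; 1 M HCl to pH 3
Reagents that add atoms: none
Why: In this Dieckmann-type intramolecular Claisen condensation the kinetic lithium enolate of the methyl ketone (formed at CH3, away from the hindered silyloxy carbon) attacks the ester in a 6-exo-trig closure that forms the C2–C3 bond of the target ring, and the second equivalent of base takes up the acidic 1,3-dione, so the silyloxy stereocentre should stay untouched.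

Step 7
Reactants: 11 oct-7-ynoic acid
Product: 12 methyl oct-7-ynoate
Conditions: MeOH, H2SO4 (cat.), reflux
Reagents that add atoms: methanol, CO
Why: Fischer esterification in excess methanol masks the acid, which would otherwise consume the borane in step 8.

Step 8
Reactants: 12 methyl oct-7-ynoate
Product: 13 methyl (7E)-8-(4,4,5,5-tetramethyl-1,3,2-dioxaborolan-2-yl)oct-7-enoate
Conditions: pinacolborane (1.2 equiv), Cp2Zr(H)Cl (10 mol%), Et3N (10 mol%), neat, 60 °C
Reagents that add atoms: pinacolborane, CC1(C)OBOC1(C)C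
Why: Zirconium-catalysed syn hydroboration of the terminal alkyne places boron on the terminal carbon and fixes the E geometry, and the ester is inert to pinacolborane.

Step 9
Reactants: 14 dec-1-yne
Product: 16 (E)-1-iododec-1-ene, via alkenylzirconocene 15 (not isolated)
Conditions: Cp2Zr(H)Cl (1.2 equiv), CH2Cl2, rt; then I2 (1.2 equiv), 0 °C
Reagents that add atoms: iodine, II
Why: Hydrozirconation adds Zr–H syn across the alkyne with zirconium on the terminal carbon, and iodinolysis of the carbon–zirconium bond proceeds with retention, fixing the E geometry.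

Step 10
Reactants: 13 methyl (7E)-8-(4,4,5,5-tetramethyl-1,3,2-dioxaborolan-2-yl)oct-7-enoate; 16 (E)-1-iododec-1-ene
Product: 17 methyl (7E,9E)-octadeca-7,9-dienoate
Conditions: Pd(PPh3)4 (5 mol%), K3PO4 (3 equiv), THF/H2O 5:1, 60 °C
Reagents that add atoms: none
Why: Suzuki–Miyaura coupling of an alkenylboronate with an alkenyl iodide proceeds with retention of both double-bond geometries and should give the 7E,9E diene.

Step 11
Reactants: 17 methyl (7E,9E)-octadeca-7,9-dienoate
Product: 18 (7E,9E)-octadeca-7,9-dienoic acid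
Conditions: LiOH·H2O (3 equiv), THF/MeOH/H2O 3:1:1, rt; then 1 M HCl
Reagents that add atoms: lithium hydroxide, [Li+].[OH-]
Why: Saponification of the methyl ester leaves the unconjugated E,E-diene unchanged.

Step 12
Reactants: 10 (4R)-4-[(tert-butyldimethylsilyl)oxy]cyclohexane-1,3-dione; 18 (7E,9E)-octadeca-7,9-dienoic acid
Product: 20 (6R)-6-[(tert-butyldimethylsilyl)oxy]-3-hydroxy-2-[(7E,9E)-octadeca-7,9-dienoyl]cyclohex-2-en-1-one, via enol ester 19 (not isolated)
Conditions: DCC (1.2 equiv), DMAP (1.2 equiv), CH2Cl2, 0 °C to rt, 24 h; 1 M HCl wash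
Reagents that add atoms: none
Why: Carbodiimide esterification gives the enol ester and DMAP then mediates the O-to-C acyl shift, the standard route to 2-acylcyclohexane-1,3-diones; both possible enol esters lead to the same C2-acyl product, and the chelated triketone is the thermodynamic sink.

Step 13
Reactants: 20 (6R)-6-[(tert-butyldimethylsilyl)oxy]-3-hydroxy-2-[(7E,9E)-octadeca-7,9-dienoyl]cyclohex-2-en-1-one
Product: 21 (6R)-3,6-dihydroxy-2-[(7E,9E)-octadeca-7,9-dienoyl]cyclohex-2-en-1-one (CNP0169831.1)
Conditions: HF·pyridine, THF, 0 °C to rt (polypropylene vessel)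
Reagents that add atoms: none
Why: Fluoride cleaves the secondary silyl ether under mildly acidic conditions that should neither isomerise the E,E-diene nor epimerise the carbinol centre, whose neighbouring carbonyl is tied up in the enolised triketone.

## Compound list

1 | 2,2,6-trimethyl-4H-1,3-dioxin-4-one | CC1=CC(=O)OC(C)(C)O1 | starting material
2 | 1,1-diethoxyethene (ketene diethyl acetal) | C=C(OCC)OCC | starting material
3 | rac-(1S,6S)-8,8-diethoxy-1,3,3-trimethyl-2,4-dioxabicyclo[4.2.0]octan-5-one (cis-fused, racemic) | C[C@]12OC(C)(C)OC(=O)[C@H]1CC2(OCC)OCC | intermediate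
4 | rac-(1S,6S)-1,3,3-trimethyl-2,4-dioxabicyclo[4.2.0]octane-5,8-dione (cis-fused, racemic) | C[C@]12OC(C)(C)OC(=O)[C@H]1CC2=O | intermediate
5 | (1S,6S,8R)-8-hydroxy-1,3,3-trimethyl-2,4-dioxabicyclo[4.2.0]octan-5-one | C[C@]12OC(C)(C)OC(=O)[C@H]1C[C@H]2O | intermediate
6 | (1R,6R,8R)-8-hydroxy-1,3,3-trimethyl-2,4-dioxabicyclo[4.2.0]octan-5-one | C[C@@]12OC(C)(C)OC(=O)[C@@H]1C[C@H]2O | intermediate
7 | (1S,6S,8R)-8-[(tert-butyldimethylsilyl)oxy]-1,3,3-trimethyl-2,4-dioxabicyclo[4.2.0]octan-5-one | C[C@]12OC(C)(C)OC(=O)[C@H]1C[C@H]2O[Si](C)(C)C(C)(C)C | intermediate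
8 | (1R,6R,8R)-8-[(tert-butyldimethylsilyl)oxy]-1,3,3-trimethyl-2,4-dioxabicyclo[4.2.0]octan-5-one | C[C@@]12OC(C)(C)OC(=O)[C@@H]1C[C@H]2O[Si](C)(C)C(C)(C)C | intermediate
9 | methyl (4R)-4-[(tert-butyldimethylsilyl)oxy]-5-oxohexanoate | COC(=O)CC[C@@H](O[Si](C)(C)C(C)(C)C)C(C)=O | intermediate
10 | (4R)-4-[(tert-butyldimethylsilyl)oxy]cyclohexane-1,3-dione | O=C1CC(=O)[C@H](O[Si](C)(C)C(C)(C)C)CC1 | intermediate
11 | oct-7-ynoic acid | C#CCCCCCC(=O)O | starting material
12 | methyl oct-7-ynoate | C#CCCCCCC(=O)OC | intermediate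
13 | methyl (7E)-8-(4,4,5,5-tetramethyl-1,3,2-dioxaborolan-2-yl)oct-7-enoate | COC(=O)CCCCC/C=C/B1OC(C)(C)C(C)(C)O1 | intermediate
14 | dec-1-yne | C#CCCCCCCCC | starting material
15 | [(1E)-dec-1-en-1-yl]zirconocene chloride, Cp2Zr(Cl)(CH=CH-C8H17) | CCCCCCCC/C=C/[Zr](Cl)(C1C=CC=C1)C1C=CC=C1 | intermediate (not isolated)
16 | (E)-1-iododec-1-ene | I/C=C/CCCCCCCC | intermediate
17 | methyl (7E,9E)-octadeca-7,9-dienoate | CCCCCCCC/C=C/C=C/CCCCCC(=O)OC | intermediate
18 | (7E,9E)-octadeca-7,9-dienoic acid | CCCCCCCC/C=C/C=C/CCCCCC(=O)O | intermediate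
19 | (4R)-4-[(tert-butyldimethylsilyl)oxy]-3-oxocyclohex-1-en-1-yl (7E,9E)-octadeca-7,9-dienoate | CCCCCCCC/C=C/C=C/CCCCCC(=O)OC1=CC(=O)[C@H](O[Si](C)(C)C(C)(C)C)CC1 | intermediate (not isolated)
20 | (6R)-6-[(tert-butyldimethylsilyl)oxy]-3-hydroxy-2-[(7E,9E)-octadeca-7,9-dienoyl]cyclohex-2-en-1-one | CCCCCCCC/C=C/C=C/CCCCCC(=O)C1=C(O)CC[C@@H](O[Si](C)(C)C(C)(C)C)C1=O | intermediate
21 | (6R)-3,6-dihydroxy-2-[(7E,9E)-octadeca-7,9-dienoyl]cyclohex-2-en-1-one | CCCCCCCC/C=C/C=C/CCCCCC(=O)C1=C(O)CC[C@@H](O)C1=O | target

## Step count and risks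

Total steps: 13. Longest linear sequence: 8 steps (steps 1–6, 12 and 13).

Steps most likely to fail:

1. Step 3. In the (1R,6R) half of 4 the catalyst has to deliver hydride to the concave face of the cyclobutanone; if the substrate's own facial preference wins there, some 8S alcohol forms and the convergence in step 5 gives 9 of lowered enantiomeric purity. Fallback (auxiliary control on a single enantiomer in place of catalyst control over a racemate; it sets out from 2 and comes back at 9): 2 is irradiated as in step 1 with (S)-2-tert-butyl-6-methyl-4H-1,3-dioxin-4-one F1, the known pivalaldehyde acetal analogue of 1 derived from (S)-3-hydroxybutanoic acid. Addition anti to the tert-butyl group should give (1S,3S,6S)-3-tert-butyl-8,8-diethoxy-1-methyl-2,4-dioxabicyclo[4.2.0]octan-5-one F2 as one enantiomer. Ketal hydrolysis as in step 2 gives (1S,3S,6S)-3-tert-butyl-1-methyl-2,4-dioxabicyclo[4.2.0]octane-5,8-dione F3. Reduction with LiBH(s-Bu)3, or with the same oxazaborolidine now acting only in the convex-face series, should give (1S,3S,6S,8R)-3-tert-butyl-8-hydroxy-1-methyl-2,4-dioxabicyclo[4.2.0]octan-5-one F4, any C8 epimer being a diastereomer removable by chromatography. Silylation as in step 4 gives (1S,3S,6S,8R)-3-tert-butyl-8-[(tert-butyldimethylsilyl)oxy]-1-methyl-2,4-dioxabicyclo[4.2.0]octan-5-one F5, and methanolysis as in step 5, with loss of pivalaldehyde in place of acetone, returns 9.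

2. Step 1. The biradical may close with loss of head-to-tail orientation (giving the 7,7-diethoxy regioisomer), or the ketene acetal may oligomerise under light or traces of acid, so that 3 is not obtained cleanly. Fallback (chiral-pool route without photochemistry; it replaces 1 and 2, so it sets out from a new commercial material and not from a numbered compound, and comes back at 10): (R)-5-oxotetrahydrofuran-2-carboxylic acid F6 (from D-glutamic acid) is converted with oxalyl chloride and catalytic DMF into (R)-5-oxotetrahydrofuran-2-carbonyl chloride F7. Me2CuLi in THF at −78 °C gives (R)-5-acetyldihydrofuran-2(3H)-one F8. LiN(SiMe3)2 then forms the methyl-ketone enolate, which attacks the lactone carbonyl (intramolecular Claisen, lactone-to-dione rearrangement) to give (R)-4-hydroxycyclohexane-1,3-dione F9. TBSCl and imidazole, followed by aqueous work-up that cleaves any silyl enol ether, give 10.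

3. Step 6. Proton transfer between the methyl-ketone enolate and unreacted ketone can move the enolate to the silyloxy-bearing carbon (epimerisation), or intermolecular Claisen condensation can compete with ring closure. Fallback (soft enolisation of an activated ester in place of a strong amide base; it sets out from 9 and comes back at 10): the methyl ester of 9 is cleaved with Me3SnOH in 1,2-dichloroethane at 60 °C to give (4R)-4-[(tert-butyldimethylsilyl)oxy]-5-oxohexanoic acid F10. Pentafluorophenol and EDC give pentafluorophenyl (4R)-4-[(tert-butyldimethylsilyl)oxy]-5-oxohexanoate F11. MgBr2·OEt2 and i-Pr2NEt in CH2Cl2 then enolise the methyl ketone under mild conditions, and the magnesium enolate closes onto the active ester to give 10.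

## Further compounds

F1 | step 3 | (S)-2-tert-butyl-6-methyl-4H-1,3-dioxin-4-one | CC1=CC(=O)O[C@@H](C(C)(C)C)O1
F2 | step 3 | (1S,3S,6S)-3-tert-butyl-8,8-diethoxy-1-methyl-2,4-dioxabicyclo[4.2.0]octan-5-one | C[C@]12O[C@H](C(C)(C)C)OC(=O)[C@H]1CC2(OCC)OCC
F3 | step 3 | (1S,3S,6S)-3-tert-butyl-1-methyl-2,4-dioxabicyclo[4.2.0]octane-5,8-dione | C[C@]12O[C@H](C(C)(C)C)OC(=O)[C@H]1CC2=O
F4 | step 3 | (1S,3S,6S,8R)-3-tert-butyl-8-hydroxy-1-methyl-2,4-dioxabicyclo[4.2.0]octan-5-one | C[C@]12O[C@H](C(C)(C)C)OC(=O)[C@H]1C[C@H]2O
F5 | step 3 | (1S,3S,6S,8R)-3-tert-butyl-8-[(tert-butyldimethylsilyl)oxy]-1-methyl-2,4-dioxabicyclo[4.2.0]octan-5-one | C[C@]12O[C@H](C(C)(C)C)OC(=O)[C@H]1C[C@H]2O[Si](C)(C)C(C)(C)C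
F6 | step 1 | (R)-5-oxotetrahydrofuran-2-carboxylic acid | OC(=O)[C@H]1CCC(=O)O1
F7 | step 1 | (R)-5-oxotetrahydrofuran-2-carbonyl chloride | O=C(Cl)[C@H]1CCC(=O)O1
F8 | step 1 | (R)-5-acetyldihydrofuran-2(3H)-one | CC(=O)[C@H]1CCC(=O)O1
F9 | step 1 | (R)-4-hydroxycyclohexane-1,3-dione | O=C1CC(=O)[C@H](O)CC1
F10 | step 6 | (4R)-4-[(tert-butyldimethylsilyl)oxy]-5-oxohexanoic acid | OC(=O)CC[C@@H](O[Si](C)(C)C(C)(C)C)C(C)=O
F11 | step 6 | pentafluorophenyl (4R)-4-[(tert-butyldimethylsilyl)oxy]-5-oxohexanoate | O=C(CC[C@@H](O[Si](C)(C)C(C)(C)C)C(C)=O)Oc1c(F)c(F)c(F)c(F)c1F
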